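**Retrosynthetic overview**
- The target is traced back to the 8α,9α-diol (9-O-angeloylation last), then to an eremophil-8-ene carrying a C11 carbinol (α-face dihydroxylation, later dehydration to the isopropenyl group).
- The Δ8 olefin and the C11 carbinol come from cyclopropylcarbinyl-to-homoallyl opening of a carane-type cyclopropyl carbinol, so ring B, C7 and the latent isopropenyl group derive from (+)-3-carene.
- Key disconnection C4–C5. The strategy rests on this bond of ring A: it joins the methyl-bearing secondary carbon C4 to the quaternary carbon C5, which lies β to the C9 oxygen of ring B, so a planar C4 radical made by hydrogen-atom transfer to a terminal alkene can close onto a C9 enone at C5.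
- The cyclisation precursor comes from 4-iodo-3-caren-5-one by Stille allylation, oxidative cleavage and asymmetric allylboration (C2 carbinol).
- Ring order: ring B (with the cyclopropane) is bought with 3-carene, ring A is the only ring formed (step 6), and the cyclopropane is opened in step 9.

Key step: step 6

Assumption and conventions: eremophilane numbering is used for all side-chain and ring atoms (β = face of the C5 methyl; "3-carene/3-caren-5-one" names keep carane numbering); allylborane 8 is taken as its commercial pentane solution (or made just before use from the B-methoxyborane and allylMgBr) and is assumed to add to the si face of the aldehyde as it does with other unbranched aldehydes.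

**Step 1**
Reactants: 1 (+)-3-carene
Product: 2 3-caren-5-one
Conditions: t-BuOOH, Cr(CO)6 (cat.), MeCN, reflux
Reagents that add atoms: tert-butyl hydroperoxide CC(C)(C)OO
Why: Chromium-catalysed allylic oxidation with t-BuOOH (hydrogen abstraction, then oxidation of the allylic position) attacks the ring methylene flanked by the alkene CH and the cyclopropane and gives the conjugated β-methyl enone known from 3-carene; no stereocentre is touched.

**Step 2**
Reactants: 2 3-caren-5-one
Product: 3 4-iodo-3-caren-5-one
Conditions: I2, pyridine/CH2Cl2 1:1, rt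
Reagents that add atoms: iodine II
Why: Johnson α-iodination of an enone (pyridine adds to the β-carbon, the enolate is iodinated, pyridine is expelled), as used for 2-iodo-3-methylcyclohex-2-enone.

**Step 3**
Reactants: 3 4-iodo-3-caren-5-one; 4 allyltributylstannane
Product: 5 4-allyl-3-caren-5-one
Conditions: Pd2(dba)3, AsPh3, CuI, NMP, 40 °C
Reagents that add atoms: none
Why: Stille coupling of an α-iodoenone, which adds readily to zerovalent palladium, with an allylstannane; AsPh3 and CuI speed up transmetallation so that the mild temperature should leave the allyl double bond out of conjugation.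

**Step 4**
Reactants: 5 4-allyl-3-caren-5-one
Product: 7 2-(5-oxo-3-caren-4-yl)acetaldehyde, via diol 6 (not isolated)
Conditions: OsO4 (cat.), NaIO4, 2,6-lutidine, dioxane/H2O 3:1, rt
Reagents that add atoms: osmium tetroxide O=[Os](=O)(=O)=O (oxygen carrier); sodium periodate [Na+].[O-][I](=O)(=O)=O (terminal oxidant)
Why: Lemieux–Johnson cleavage: OsO4 dihydroxylates the electron-rich monosubstituted alkene and leaves the electron-poor tetrasubstituted enone double bond, and periodate cleaves the diol; lutidine buffers the mixture so that the β,γ-unsaturated aldehyde, which is used at once, should not isomerise.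

**Step 5**
Reactants: 7 2-(5-oxo-3-caren-4-yl)acetaldehyde; 8 B-allylbis[(1R,2S,3R,5R)-isopinocampheyl]borane
Product: 10 4-[(2S)-2-hydroxypent-4-en-1-yl]-3-caren-5-one, via O-borinate 9 (not isolated)
Conditions: 8 (1.2 equiv), Et2O, −78 °C; then HOCH2CH2NH2, rt
Reagents that add atoms: none
Why: Brown asymmetric allylboration through a chair six-membered transition state: the aldehyde reacts at −78 °C while the hindered conjugated ketone does not, the reagent of the (+)-α-pinene series delivers allyl to the si face and so sets C2 as S, and the ethanolamine work-up frees the alcohol without peroxide.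

**Step 6**
Reactants: 10 4-[(2S)-2-hydroxypent-4-en-1-yl]-3-caren-5-one
Product: 11 2α-hydroxy-8,11-cycloeremophilan-9-one (4β-methyl; 5β-methyl; 10α-H; cyclopropane on the β face)
Conditions: Fe(acac)3 (30 mol %), PhSiH3 (slow addition), EtOH/(CH2OH)2 5:1, 60 °C, 0.01 M, degassed
Reagents that add atoms: none
Why: An Fe–H species made from Fe(acac)3 and PhSiH3 gives a hydrogen atom to the terminal alkene carbon (which becomes the C15 methyl), the nucleophilic secondary C4 radical adds to the enone β-carbon C5, and the C10 α-keto radical, whose spin does not reach C9 and therefore leaves the cyclopropane closed, is reduced to the enol(ate) and protonated; this is the intramolecular form of the iron-catalysed MHAT reductive olefin–enone coupling (a Giese radical cyclisation). Ring A closes 6-endo-trig, because attack at C5 is polarity-matched and gives a stabilised radical, while 5-exo attack at the α-carbon C10 is mismatched and would build a spiro centre. C5 is set by the gem-dimethylcyclopropane, whose endo methyl lies over the β face of the flat carenone ring, so the new bond forms on the α face and the C5 methyl is left β. C4 is set in a chair-like closure in which the oxygen on the fixed C2 centre is axial on the α side, so the methyl of the planar radical turns equatorial (β) to avoid a syn-diaxial contact with it. C10 is set by protonation on the α face, where the syn-axial C2 hydroxyl (kept free through this step for that purpose) can pass a proton on while the β face is covered by the C5 methyl and the endo cyclopropane methyl; this should give the trans ring fusion under kinetic control, which is why the product is not exposed to base. The step therefore needs 6-endo over 5-exo closure, α attack at C5, an equatorial C4 methyl and α protonation at C10, and relies for them on the enone polarity, the cyclopropane, the C2 stereocentre and its free hydroxyl; high dilution and slow silane addition hold back simple reduction of the radical.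

**Step 7**
Reactants: 11 2α-hydroxy-8,11-cycloeremophilan-9-one
Product: 12 2α-acetoxy-8,11-cycloeremophilan-9-one
Conditions: Ac2O, pyridine, DMAP (cat.), CH2Cl2, rt
Reagents that add atoms: acetic anhydride CC(=O)OC(C)=O
Why: DMAP-catalysed acylation of the only hydroxyl; the medium is too weakly basic to enolise the ketone toward C10.

**Step 8**
Reactants: 12 2α-acetoxy-8,11-cycloeremophilan-9-one
Product: 13 2α-acetoxy-8,11-cycloeremophilan-9β-ol
Conditions: NaBH4, CeCl3·7H2O, MeOH, 0 °C
Reagents that add atoms: none
Why: Luche-type borohydride reduction with hydride expected from the α face, away from the cyclopropane methyl and the C5 methyl; either C9 epimer serves because this centre is ionised in the next step, and the acetate is stable to NaBH4.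

**Step 9**
Reactants: 13 2α-acetoxy-8,11-cycloeremophilan-9β-ol
Product: 14 2α-acetoxyeremophil-8-en-11-ol (7αH; 10αH)
Conditions: HClO4 (cat.), dioxane/H2O 3:1, rt, stopped at full conversion of 13
Reagents that add atoms: water O
Why: Cyclopropylcarbinyl-to-homoallyl rearrangement: ionisation at C9 is assisted by the C8–C11 bond, the only cyclopropane bond aligned with the empty orbital and the one that gives a tertiary cation, and water captures C11, as in the acid hydration of 2-carene oxide to p-menth-2-ene-1,8-diol; C7 keeps its configuration because the C7–C11 bond is not broken.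

**Step 10**
Reactants: 14 2α-acetoxyeremophil-8-en-11-ol
Product: 15 2α-acetoxyeremophilane-8α,9α,11-triol
Conditions: OsO4 (cat.), NMO, acetone/H2O 4:1, rt
Reagents that add atoms: osmium tetroxide O=[Os](=O)(=O)=O (oxygen carrier); N-methylmorpholine N-oxide C[N+]1([O-])CCOCC1; water O
Why: Upjohn dihydroxylation, a syn addition to the only alkene from the α face because the β face is covered by the allylic C7 substituent and the axial C5 methyl; this sets C8 and C9 with both oxygens α.

**Step 11**
Reactants: 15 2α-acetoxyeremophilane-8α,9α,11-triol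
Product: 16 2α-acetoxy-8α,9α-(isopropylidenedioxy)eremophilan-11-ol
Conditions: Me2C(OMe)2, PPTS (cat.), CH2Cl2, rt
Reagents that add atoms: 2,2-dimethoxypropane COC(C)(C)OC
Why: Acid-catalysed transacetalisation closes the five-membered acetonide on the cis-1,2-diol and leaves the hindered tertiary C11 alcohol free.

**Step 12**
Reactants: 16 2α-acetoxy-8α,9α-(isopropylidenedioxy)eremophilan-11-ol
Product: 17 2α-acetoxy-8α,9α-(isopropylidenedioxy)eremophil-11-ene
Conditions: SOCl2, pyridine, CH2Cl2, −30 to 0 °C
Reagents that add atoms: none
Why: Dehydration of a tertiary alcohol through its chlorosulfite with pyridine as base (E2-type); the six methyl hydrogens should react in preference to the single hindered C7 hydrogen next to the acetonide, so the isopropenyl isomer should prevail over the isopropylidene isomer, which is removed by chromatography.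

**Step 13**
Reactants: 17 2α-acetoxy-8α,9α-(isopropylidenedioxy)eremophil-11-ene
Product: 18 2α-acetoxyeremophil-11-ene-8α,9α-diol
Conditions: AcOH/H2O 4:1, 45 °C
Reagents that add atoms: none
Why: Mild aqueous acid hydrolysis of the acetonide; the acetate and the 1,1-disubstituted alkene tolerate dilute acetic acid at this temperature.

**Step 14**
Reactants: 18 2α-acetoxyeremophil-11-ene-8α,9α-diol; 19 angelic acid
Product: 21 2α-acetoxy-9α-angeloyloxyeremophil-11-en-8α-ol (target), via mixed anhydride 20 (not isolated)
Conditions: 19, 2,4,6-Cl3C6H2COCl, Et3N, toluene, rt; then 18 (limiting), 80 °C, no DMAP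
Reagents that add atoms: none
Why: Yamaguchi esterification with the preformed mixed anhydride and without DMAP, the established way to transfer an angeloyl group without Z-to-E isomerisation; the equatorial C9 hydroxyl beside the ring-fusion CH should be acylated before the axial C8 hydroxyl beside the isopropenyl-bearing C7.

**Compound list**
1 | (+)-3-carene, (1S,6R)-3,7,7-trimethylbicyclo[4.1.0]hept-3-ene | CC1(C)[C@H]2CC(C)=CC[C@@H]12 | starting material
2 | 3-caren-5-one, (1R,6S)-4,7,7-trimethylbicyclo[4.1.0]hept-3-en-2-one | CC1(C)[C@H]2CC(C)=CC(=O)[C@@H]12 | intermediate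
3 | 4-iodo-3-caren-5-one | CC1(C)[C@H]2CC(C)=C(I)C(=O)[C@@H]12 | intermediate
4 | allyltributylstannane | C=CC[Sn](CCCC)(CCCC)CCCC | starting material
5 | 4-allyl-3-caren-5-one | CC1(C)[C@H]2CC(C)=C(CC=C)C(=O)[C@@H]12 | intermediate
6 | 4-(2,3-dihydroxypropyl)-3-caren-5-one (both carbinol epimers) | CC1(C)[C@H]2CC(C)=C(CC(O)CO)C(=O)[C@@H]12 | intermediate
7 | 2-(5-oxo-3-caren-4-yl)acetaldehyde | CC1(C)[C@H]2CC(C)=C(CC=O)C(=O)[C@@H]12 | intermediate
8 | B-allylbis[(1R,2S,3R,5R)-isopinocampheyl]borane, (+)-α-pinene series | C=CCB([C@@H]1C[C@@H]2C[C@H]([C@H]1C)C2(C)C)[C@@H]1C[C@@H]2C[C@H]([C@H]1C)C2(C)C | starting material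
9 | O-bis(isopinocampheyl)boryl ether of 10 | CC1(C)[C@H]2CC(C)=C(C[C@@H](OB([C@@H]3C[C@@H]4C[C@H]([C@H]3C)C4(C)C)[C@@H]3C[C@@H]4C[C@H]([C@H]3C)C4(C)C)CC=C)C(=O)[C@@H]12 | intermediate
10 | 4-[(2S)-2-hydroxypent-4-en-1-yl]-3-caren-5-one (key-step precursor) | CC1(C)[C@H]2CC(C)=C(C[C@@H](O)CC=C)C(=O)[C@@H]12 | intermediate
11 | 2α-hydroxy-8,11-cycloeremophilan-9-one, 4β,5β-dimethyl, 10α-H, cyclopropane β (key-step product) | CC1(C)[C@H]2C[C@]3(C)[C@@H](C)C[C@H](O)C[C@H]3C(=O)[C@@H]12 | intermediate
12 | 2α-acetoxy-8,11-cycloeremophilan-9-one | CC1(C)[C@H]2C[C@]3(C)[C@@H](C)C[C@H](OC(C)=O)C[C@H]3C(=O)[C@@H]12 | intermediate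
13 | 2α-acetoxy-8,11-cycloeremophilan-9β-ol | CC1(C)[C@H]2C[C@]3(C)[C@@H](C)C[C@H](OC(C)=O)C[C@H]3[C@@H](O)[C@@H]12 | intermediate
14 | 2α-acetoxyeremophil-8-en-11-ol, 7αH, 10αH | CC(C)(O)[C@H]1C[C@]2(C)[C@@H](C)C[C@H](OC(C)=O)C[C@H]2C=C1 | intermediate
15 | 2α-acetoxyeremophilane-8α,9α,11-triol | CC(C)(O)[C@H]1C[C@]2(C)[C@@H](C)C[C@H](OC(C)=O)C[C@H]2[C@H](O)[C@@H]1O | intermediate
16 | 2α-acetoxy-8α,9α-(isopropylidenedioxy)eremophilan-11-ol | CC(C)(O)[C@H]1C[C@]2(C)[C@@H](C)C[C@H](OC(C)=O)C[C@H]2[C@@H]3OC(C)(C)O[C@H]13 | intermediate
17 | 2α-acetoxy-8α,9α-(isopropylidenedioxy)eremophil-11-ene | C=C(C)[C@H]1C[C@]2(C)[C@@H](C)C[C@H](OC(C)=O)C[C@H]2[C@@H]3OC(C)(C)O[C@H]13 | intermediate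
18 | 2α-acetoxyeremophil-11-ene-8α,9α-diol | C=C(C)[C@H]1C[C@]2(C)[C@@H](C)C[C@H](OC(C)=O)C[C@H]2[C@H](O)[C@@H]1O | intermediate
19 | angelic acid, (Z)-2-methylbut-2-enoic acid | C/C=C(/C)C(=O)O | starting material
20 | angelic 2,4,6-trichlorobenzoic anhydride | C/C=C(/C)C(=O)OC(=O)c1c(Cl)cc(Cl)cc1Cl | intermediate
21 | 2α-acetoxy-9α-angeloyloxyeremophil-11-en-8α-ol (CNP0217919.1) | C=C(C)[C@H]1C[C@]2(C)[C@@H](C)C[C@H](OC(C)=O)C[C@H]2[C@H](OC(=O)/C(C)=C\C)[C@@H]1O | target

**Step count and risks**
Total steps: 14. Longest linear sequence: 14 steps, from (+)-3-carene.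

Steps most likely to fail:

Step 6. The secondary C4 radical adds only slowly to the fully substituted C5, so it may take a second hydrogen atom first and the side chain is merely hydrogenated. Fallback, from 10 back to 12: 10 is acetylated (Ac2O, pyridine) to the acetoxy enone F1. Tsuji–Wacker oxidation (PdCl2, CuCl, O2, DMF/H2O) gives the methyl ketone F2. NaBH4 in MeOH at −40 °C reduces the saturated ketone ahead of the hindered conjugated one to the secondary alcohol F3 (C4 epimers, which do not matter). Appel iodination (I2, PPh3, imidazole) gives the secondary iodide F4. Bu3SnH and AIBN, added by syringe pump to a dilute solution in refluxing benzene, generate the same C4 radical by iodine abstraction, with the stannane concentration held low enough for the slow 6-endo closure to outrun reduction; this should give 12 directly.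

Step 9. The tertiary C11 cation may lose a proton, or product 14 may ionise again in the acid, so that dienes accumulate in place of the carbinol. Fallback, from 13 back to 14: 13 is converted at −40 °C with Ms2O and 2,6-lutidine in CH2Cl2 into the mesylate F5, which is solvolysed without isolation in acetone/water buffered with NaHCO3; ionisation then happens once, under non-acidic conditions in which 14 cannot re-ionise.

Step 14. Acyl transfer may go to the C8 hydroxyl or the ester may migrate between the cis hydroxyls at 80 °C, and the angeloyl group may isomerise to tigloyl. Fallback, from 18 to 21: 18 is heated with Bu2SnO in toluene with removal of water to give the dibutylstannylene acetal F6, which activates the equatorial C9 oxygen; angeloyl chloride F7 (from the potassium salt of 19 and oxalyl chloride in Et2O at 0 °C) is added at 0 °C in CH2Cl2 without amine base and should give 21 after aqueous work-up.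

**Further compounds**
F1 | step 6 | 4-[(2S)-2-acetoxypent-4-en-1-yl]-3-caren-5-one | CC1(C)[C@H]2CC(C)=C(C[C@@H](OC(C)=O)CC=C)C(=O)[C@@H]12
F2 | step 6 | 4-[(2R)-2-acetoxy-4-oxopentyl]-3-caren-5-one | CC1(C)[C@H]2CC(C)=C(C[C@@H](OC(C)=O)CC(C)=O)C(=O)[C@@H]12
F3 | step 6 | 4-[(2R)-2-acetoxy-4-hydroxypentyl]-3-caren-5-one (C4 epimers) | CC1(C)[C@H]2CC(C)=C(C[C@@H](OC(C)=O)CC(C)O)C(=O)[C@@H]12
F4 | step 6 | 4-[(2R)-2-acetoxy-4-iodopentyl]-3-caren-5-one (C4 epimers) | CC1(C)[C@H]2CC(C)=C(C[C@@H](OC(C)=O)CC(C)I)C(=O)[C@@H]12
F5 | step 9 | 9-O-methanesulfonate of 13 | CC1(C)[C@H]2C[C@]3(C)[C@@H](C)C[C@H](OC(C)=O)C[C@H]3[C@@H](OS(C)(=O)=O)[C@@H]12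
F6 | step 14 | 8,9-O-dibutylstannylene acetal of 18 | C=C(C)[C@H]1C[C@]2(C)[C@@H](C)C[C@H](OC(C)=O)C[C@H]2[C@@H]3O[Sn](CCCC)(CCCC)O[C@H]13
F7 | step 14 | angeloyl chloride | C/C=C(/C)C(Cl)=O
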